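**Plan**
- Retrosynthesis: the two O–CH3 bonds are cut first. The CH2–CH2 bridge between ring A (the 1,4-disubstituted ring) and ring C (the 1,2,3-trisubstituted ring) is then cut, at the C=C level, to an open-chain dialdehyde. The second bridge (rings B/D) is cut at the C≡C level (Sonogashira), and the two diaryl ether C–O bonds are cut last (SNAr).
- Enabling feature: the two bridge carbons to be joined sit para (ring A) and ortho (ring C) to the two diaryl ether oxygens. As formyl groups they activate the C–F bonds of 4-fluorobenzaldehyde and 2-fluoro-3-methoxybenzaldehyde for SNAr. The same two carbons thus build both ether bonds first and are then joined by low-valent titanium.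
- Forward order: ether A–O–B (step 1) and ether D–O–C (step 2); alkyne B–C≡C–D (step 3); saturation to a flexible chain (step 4); 18-membered ring by intramolecular McMurry coupling (step 5); saturation (step 6); demethylation (step 7).
- Stereochemistry: the target is achiral with no stereocentres. The transient stereo-elements (alkene geometries, pinacol centres) are all erased.

Key step: step 5

Remark: compounds 1, 2, 4 and 5 are assumed to be purchasable, and the methyl ethers are carried as phenol protection to the last step.
Remark: phenoxide salts formed by simple proton transfer and catalyst-bound species are treated as forms of the reactant or catalyst and are not numbered; covalent intermediates that persist in the flask are numbered.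

**Route**

Step 1
Reactants: 1 5-bromo-2-methoxyphenol; 2 4-fluorobenzaldehyde
Product: 3 4-(5-bromo-2-methoxyphenoxy)benzaldehyde
Conditions: K2CO3, DMF, 130 °C
Reagents that add atoms: none
Why: Nucleophilic aromatic substitution (SNAr, addition–elimination) in which the phenoxide of 1 adds para to the formyl group of 2, which stabilises the Meisenheimer intermediate, and fluoride leaves, while the unactivated C–Br bond is untouched.

Step 2
Reactants: 4 3-ethynylphenol; 5 2-fluoro-3-methoxybenzaldehyde
Product: 6 2-(3-ethynylphenoxy)-3-methoxybenzaldehyde
Conditions: K2CO3, DMAc, 120 °C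
Reagents that add atoms: none
Why: SNAr again, the C–F bond of 5 lying ortho to the formyl group so that the phenoxide of 4 displaces fluoride through a formyl-stabilised Meisenheimer intermediate, while carbonate is too weak a base to deprotonate the terminal alkyne.

Step 3
Reactants: 3 4-(5-bromo-2-methoxyphenoxy)benzaldehyde; 6 2-(3-ethynylphenoxy)-3-methoxybenzaldehyde
Product: 7 2-(3-{[3-(4-formylphenoxy)-4-methoxyphenyl]ethynyl}phenoxy)-3-methoxybenzaldehyde
Conditions: Pd(PhCN)2Cl2 (cat.), [HP(t-Bu)3]BF4 (cat.), CuI (cat.), i-Pr2NH, 1,4-dioxane, degassed, rt to 45 °C
Reagents that add atoms: none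
Why: Sonogashira coupling in which the bulky, electron-rich Pd/P(t-Bu)3 catalyst should insert even into the electron-rich C–Br bond para to the methoxy group at mild temperature, the copper acetylide of 6 transmetallates, and both formyl groups are inert to the conditions.

Step 4
Reactants: 7 2-(3-{[3-(4-formylphenoxy)-4-methoxyphenyl]ethynyl}phenoxy)-3-methoxybenzaldehyde
Product: 9 2-(3-{2-[3-(4-formylphenoxy)-4-methoxyphenyl]ethyl}phenoxy)-3-methoxybenzaldehyde, via (Z)-stilbene dialdehyde 8 (not isolated)
Conditions: H2 (1 atm), 10% Pd/C, Ph2S (cat.), EtOAc, rt
Reagents that add atoms: none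
Why: Heterogeneous catalytic hydrogenation that should reduce the diarylalkyne through the Z-alkene 8 to the CH2–CH2 bridge, the sulfide-poisoned palladium surface being too weakly active to reduce aryl aldehydes or cleave aryl ethers, and no stereocentre is formed.

Step 5
Reactants: 9 2-(3-{2-[3-(4-formylphenoxy)-4-methoxyphenyl]ethyl}phenoxy)-3-methoxybenzaldehyde
Product: 11 macrocyclic stilbene (marchantin C di-O-methyl ether bearing CH=CH in place of the CH2–CH2 bridge between rings A and C; Z isomer drawn), via titanium pinacolate 10 (not isolated)
Conditions: TiCl4, Zn, pyridine, THF, reflux; 9 added by syringe pump (high dilution, about 1 mM); then aq. K2CO3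
Reagents that add atoms: none
Why: Low-valent titanium made from TiCl4 and Zn transfers one electron to each formyl group, the two titanium-bound ketyl radicals couple carbon to carbon to give the cyclic titanium pinacolate 10, and at reflux both C–O bonds are cleaved on the oxophilic metal to release the C=C bond of 11. The closest known reaction type is the intramolecular McMurry coupling of aryl dialdehydes to macrocyclic stilbenes, established for cyclophanes and for diaryl-ether-bridged bibenzyl macrocycles of this size. The one ring closed is the 18-membered macrocycle, formed end to end by joining two trigonal formyl carbons, the para carbon substituent of ring A and the ortho carbon substituent of ring C. No stereocentre survives the step, since the two carbinol centres of 10 are destroyed on deoxygenation and the alkene geometry (Z expected for this ring, an E/Z mixture being equally serviceable) is erased in step 6. The selectivity needed is ring closure over intermolecular coupling; it is secured by slow addition that keeps free dialdehyde at millimolar level, by the flexible CH2–CH2 bridge made in step 4 and the two bent diaryl ether hinges that let the chain fold until its ends meet, and by the absence of any other group reducible by low-valent titanium (methyl and diaryl ethers are inert).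

Step 6
Reactants: 11 macrocyclic stilbene
Product: 12 marchantin C di-O-methyl ether
Conditions: H2 (1 atm), 10% Pd/C, EtOAc/EtOH, rt
Reagents that add atoms: none
Why: Catalytic hydrogenation of the stilbene C=C on Pd/C should give the CH2–CH2 bridge and erase the alkene geometry, methyl and diaryl ethers being stable and no stereocentre resulting.

Step 7
Reactants: 12 marchantin C di-O-methyl ether
Product: 14 marchantin C, via bis(dibromoboryl) ether 13 (not isolated)
Conditions: BBr3, CH2Cl2, −78 °C to rt; then H2O
Reagents that add atoms: boron tribromide, BrB(Br)Br (its boron and bromine stand in intermediate 13 only; 14 keeps none of them)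
Why: Lewis-acid ether cleavage in which BBr3 coordinates each methoxy oxygen and bromide attacks the methyl carbon (SN2) to give the aryl dibromoborate 13 and bromomethane, aqueous work-up then freeing both phenols, while the diaryl ether bonds persist because SN2 at an aryl carbon is not possible.

**Compound list**

1 | 5-bromo-2-methoxyphenol | COc1ccc(Br)cc1O | starting material
2 | 4-fluorobenzaldehyde | O=Cc1ccc(F)cc1 | starting material
3 | 4-(5-bromo-2-methoxyphenoxy)benzaldehyde | COc1ccc(Br)cc1Oc1ccc(C=O)cc1 | intermediate
4 | 3-ethynylphenol | C#Cc1cccc(O)c1 | starting material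
5 | 2-fluoro-3-methoxybenzaldehyde | COc1cccc(C=O)c1F | starting material
6 | 2-(3-ethynylphenoxy)-3-methoxybenzaldehyde | COc1cccc(C=O)c1Oc1cccc(C#C)c1 | intermediate
7 | 2-(3-{[3-(4-formylphenoxy)-4-methoxyphenyl]ethynyl}phenoxy)-3-methoxybenzaldehyde | COc1ccc(C#Cc2cccc(Oc3c(C=O)cccc3OC)c2)cc1Oc1ccc(C=O)cc1 | intermediate
8 | 2-(3-{(Z)-2-[3-(4-formylphenoxy)-4-methoxyphenyl]ethenyl}phenoxy)-3-methoxybenzaldehyde (not isolated) | COc1ccc(/C=C\c2cccc(Oc3c(C=O)cccc3OC)c2)cc1Oc1ccc(C=O)cc1 | intermediate
9 | 2-(3-{2-[3-(4-formylphenoxy)-4-methoxyphenyl]ethyl}phenoxy)-3-methoxybenzaldehyde | COc1ccc(CCc2cccc(Oc3c(C=O)cccc3OC)c2)cc1Oc1ccc(C=O)cc1 | intermediate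
10 | titanium-bound macrocyclic pinacolate (not isolated; shown as the free 1,2-diol, mixture of diastereomers, both centres destroyed in the same step) | COc1ccc2cc1Oc1ccc(cc1)C(O)C(O)c1cccc(OC)c1Oc1cccc(c1)CC2 | intermediate
11 | macrocyclic stilbene: marchantin C di-O-methyl ether with CH=CH in place of the CH2–CH2 bridge between rings A and C (Z isomer drawn, E/Z mixture acceptable) | COc1ccc2cc1Oc1ccc(cc1)/C=C\c1cccc(OC)c1Oc1cccc(c1)CC2 | intermediate
12 | marchantin C di-O-methyl ether | COc1ccc2cc1Oc1ccc(cc1)CCc1cccc(OC)c1Oc1cccc(c1)CC2 | intermediate
13 | marchantin C bis(O-dibromoboryl) ether (not isolated) | BrB(Br)Oc1ccc2cc1Oc1ccc(cc1)CCc1cccc(OB(Br)Br)c1Oc1cccc(c1)CC2 | intermediate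
14 | marchantin C | Oc1ccc2cc1Oc1ccc(cc1)CCc1cccc(O)c1Oc1cccc(c1)CC2 | target

**Step count and risks**

Total step count: 7. Longest linear sequence: 6 steps (step 1 or 2, then steps 3 to 7).

Steps most likely to fail:

Step 5 (McMurry ring closure). At the dilution needed for an 18-membered ring, the titanium-mediated coupling may take place between molecules (oligomerisation) or stop at the pinacol stage instead of closing and deoxygenating. The fallback closes the same bond at the sp3 level. It sets out from dialdehyde 9: reduction with NaBH4 (MeOH/THF, 0 °C) should give the bis(benzylic alcohol) F1, and PBr3 (CH2Cl2, 0 °C) should convert it into the bis(benzylic bromide) F2. An intramolecular Wurtz coupling (Na, catalytic tetraphenylethene, THF, high dilution) should then close the ring directly to the saturated macrocycle 12, where the route is rejoined; step 6 is then not needed.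

Step 4 (chemoselective alkyne hydrogenation). Chemoselectivity may be lost on the catalyst surface, with reduction of one or both formyl groups, or the reduction may stall at the alkene stage on the poisoned catalyst. The fallback replaces chemoselectivity by protection and sets out from alkyne dialdehyde 7. Both formyl groups are masked with ethylene glycol (cat. p-TsOH, toluene, reflux, azeotropic removal of water) to give the bis(1,3-dioxolane) alkyne F3. Unpoisoned hydrogenation (H2, Pd/C, EtOAc, trace Et3N) should give the saturated bis(1,3-dioxolane) F4, and aqueous HCl in THF should release dialdehyde 9, where the route is rejoined.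

Step 2 (SNAr with the alkynyl phenol). Substitution at the C–F bond flanked by formyl and methoxy groups may be slow, so that prolonged heating with base consumes the terminal alkyne (phenoxide addition, oligomerisation). The fallback introduces the alkyne only after the ether bond and sets out from fluoroaldehyde 5. The substitution is run with 3-iodophenol, which tolerates forcing conditions (Cs2CO3, DMSO, 130 °C), to give 2-(3-iodophenoxy)-3-methoxybenzaldehyde F5. Sonogashira coupling with ethynyltrimethylsilane (Pd(PPh3)2Cl2, CuI, Et3N, rt) should give 3-methoxy-2-{3-[(trimethylsilyl)ethynyl]phenoxy}benzaldehyde F6, and K2CO3 in MeOH should remove the silyl group to give 6, where the route is rejoined.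

**Further compounds**

F1 | step 5 | bis(benzylic alcohol): compound 9 with both CHO groups as CH2OH | COc1ccc(CCc2cccc(Oc3c(CO)cccc3OC)c2)cc1Oc1ccc(CO)cc1
F2 | step 5 | bis(benzylic bromide): compound 9 with both CHO groups as CH2Br | COc1ccc(CCc2cccc(Oc3c(CBr)cccc3OC)c2)cc1Oc1ccc(CBr)cc1
F3 | step 4 | bis(1,3-dioxolane) of alkyne dialdehyde 7 | COc1ccc(C#Cc2cccc(Oc3c(C4OCCO4)cccc3OC)c2)cc1Oc1ccc(C2OCCO2)cc1
F4 | step 4 | bis(1,3-dioxolane) of saturated dialdehyde 9 | COc1ccc(CCc2cccc(Oc3c(C4OCCO4)cccc3OC)c2)cc1Oc1ccc(C2OCCO2)cc1
F5 | step 2 | 2-(3-iodophenoxy)-3-methoxybenzaldehyde | COc1cccc(C=O)c1Oc1cccc(I)c1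
F6 | step 2 | 3-methoxy-2-{3-[(trimethylsilyl)ethynyl]phenoxy}benzaldehyde | COc1cccc(C=O)c1Oc1cccc(C#C[Si](C)(C)C)c1
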